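**Retrosynthetic overview**
1. Feature: chroman C2 is both the benzylic carbon of ring B (the 3,5-diformyl-2,4,6-trihydroxyphenyl ring) and the carbon bonded to O1, so it is the methide carbon of a ring-B ortho-quinone methide that the C8a hydroxyl of ring A can capture.
2. Target ⇒ 5,7-di-O-methyl ether 22 (cleavage of the two methyl ethers beside the C6 ketone) ⇒ lactol 16 + 2,4-diformylphloroglucinol 19, forming C2–C1′ and then O1–C2.
3. Lactol 16 ⇒ O-benzyl aldehyde 14 ⇒ thioester 13 ⇒ Evans alkylation of imide 10 with benzylic bromide 9, which sets C3. The aldehyde level is reached from the thioester with Pd/C and Et3SiH so that no hydride reagent meets the C6 ketone.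
4. Bromide 9 ⇒ ketone phenol 4 (ortho-formylation, benzylation, reduction, bromination) ⇒ aldehyde 1 + Grignard reagent 2; 19 ⇒ phloroglucinol 17.
5. Ring order: rings A and B are bought as arenes; the pyran ring is the only ring made, transiently as the lactol in step 10 and finally in step 12.

Key step: step 12

Assumption: imide 10 is bought as such, and lactol 16 is used as its anomeric mixture because C2 is rebuilt in step 12.

**Step 1**
Reactants: 1 4-hydroxy-2,6-dimethoxybenzaldehyde; 2 isobutylmagnesium bromide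
Product: 3 4-(1-hydroxy-3-methylbutyl)-3,5-dimethoxyphenol (racemic)
Conditions: iBuMgBr (3 equiv), THF, 0 °C → rt; aq NH4Cl; used crude
Reagents that add atoms: none
Why: Grignard 1,2-addition to the aldehyde after one equivalent of 2 has been spent on the phenolic hydroxyl; the carbinol centre is racemic and is removed in step 2.

**Step 2**
Reactants: 3 4-(1-hydroxy-3-methylbutyl)-3,5-dimethoxyphenol
Product: 4 1-(4-hydroxy-2,6-dimethoxyphenyl)-3-methylbutan-1-one
Conditions: DDQ, 1,4-dioxane, rt
Reagents that add atoms: none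
Why: DDQ dehydrogenation of a para-hydroxybenzylic alcohol, in which hydride loss from the carbinol carbon is assisted by the para hydroxyl and the two ortho methoxy groups, should stop at the aryl ketone because the product ring is deactivated.

**Step 3**
Reactants: 4 1-(4-hydroxy-2,6-dimethoxyphenyl)-3-methylbutan-1-one
Product: 6 6-hydroxy-2,4-dimethoxy-3-(3-methylbutanoyl)benzaldehyde, via salicyl alcohol 5 (not isolated)
Conditions: MgCl2, Et3N, (CH2O)n, MeCN, reflux; aq HCl
Reagents that add atoms: paraformaldehyde (as formaldehyde), C=O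
Why: Casnati–Skattebøl ortho-formylation, in which the magnesium phenoxide delivers formaldehyde to an ortho carbon (the two are equivalent by symmetry) to give 5, which a second formaldehyde oxidises by hydride transfer; the hindered ketone should not take part.

**Step 4**
Reactants: 6 6-hydroxy-2,4-dimethoxy-3-(3-methylbutanoyl)benzaldehyde
Product: 7 6-(benzyloxy)-2,4-dimethoxy-3-(3-methylbutanoyl)benzaldehyde
Conditions: BnBr, K2CO3, DMF, rt → 50 °C
Reagents that add atoms: benzyl bromide, BrCc1ccccc1
Why: Williamson ether synthesis on the acidic phenol masks the future O1 for the base-mediated steps with a group that is later removed under neutral conditions.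

**Step 5**
Reactants: 7 6-(benzyloxy)-2,4-dimethoxy-3-(3-methylbutanoyl)benzaldehyde
Product: 8 1-[4-(benzyloxy)-3-(hydroxymethyl)-2,6-dimethoxyphenyl]-3-methylbutan-1-one
Conditions: NaBH4, MeOH/THF, −20 °C → 0 °C
Reagents that add atoms: none
Why: Borohydride reduction chemoselective for the aldehyde, because the aryl ketone is twisted and shielded by two ortho methoxy groups and should react far more slowly at low temperature.

**Step 6**
Reactants: 8 1-[4-(benzyloxy)-3-(hydroxymethyl)-2,6-dimethoxyphenyl]-3-methylbutan-1-one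
Product: 9 1-[4-(benzyloxy)-3-(bromomethyl)-2,6-dimethoxyphenyl]-3-methylbutan-1-one
Conditions: CBr4, PPh3, CH2Cl2, 0 °C; used at once without purification
Reagents that add atoms: carbon tetrabromide, BrC(Br)(Br)Br
Why: The Appel reaction converts the primary benzylic alcohol into the bromide under neutral conditions, avoiding acid that would ionise this electron-rich benzylic position.

**Step 7**
Reactants: 10 (4S)-4-benzyl-3-(3-methylbutanoyl)-1,3-oxazolidin-2-one; 9 1-[4-(benzyloxy)-3-(bromomethyl)-2,6-dimethoxyphenyl]-3-methylbutan-1-one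
Product: 12 (4S)-4-benzyl-3-[(2S)-2-{[6-(benzyloxy)-2,4-dimethoxy-3-(3-methylbutanoyl)phenyl]methyl}-3-methylbutanoyl]-1,3-oxazolidin-2-one, via sodium Z-enolate 11 (not isolated)
Conditions: NaN(SiMe3)2, THF, −78 °C; then 9, −78 → −20 °C
Reagents that add atoms: none
Why: Evans asymmetric alkylation, in which the chelated Z-enolate 11 is blocked on the face of the C4 benzyl group of the auxiliary, so 9 enters from the other face and sets the 2S centre (the future C3); the weakly basic imide enolate should leave the hindered ketone alone.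

**Step 8**
Reactants: 12 (4S)-4-benzyl-3-[(2S)-2-{[6-(benzyloxy)-2,4-dimethoxy-3-(3-methylbutanoyl)phenyl]methyl}-3-methylbutanoyl]-1,3-oxazolidin-2-one
Product: 13 S-ethyl (2S)-2-{[6-(benzyloxy)-2,4-dimethoxy-3-(3-methylbutanoyl)phenyl]methyl}-3-methylbutanethioate
Conditions: EtSH, n-BuLi, THF, 0 °C
Reagents that add atoms: ethanethiol (as its lithium thiolate), CCS
Why: Acyl substitution by the soft lithium thiolate at the exocyclic imide carbonyl releases the auxiliary and should give the thioester without epimerising the α-centre or touching the ketone.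

**Step 9**
Reactants: 13 S-ethyl (2S)-2-{[6-(benzyloxy)-2,4-dimethoxy-3-(3-methylbutanoyl)phenyl]methyl}-3-methylbutanethioate
Product: 14 (2S)-2-{[6-(benzyloxy)-2,4-dimethoxy-3-(3-methylbutanoyl)phenyl]methyl}-3-methylbutanal
Conditions: Et3SiH, 10% Pd/C, acetone, rt
Reagents that add atoms: none
Why: Fukuyama reduction, in which the C–S bond adds to zerovalent palladium and the silane delivers hydride to the acylpalladium species, gives the aldehyde under neutral conditions that spare the ketone, the benzyl ether and the α-stereocentre.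

**Step 10**
Reactants: 14 (2S)-2-{[6-(benzyloxy)-2,4-dimethoxy-3-(3-methylbutanoyl)phenyl]methyl}-3-methylbutanal
Product: 16 1-[(3S)-2-hydroxy-5,7-dimethoxy-3-(propan-2-yl)-3,4-dihydro-2H-chromen-6-yl]-3-methylbutan-1-one (anomeric mixture), via hydroxy aldehyde 15 (not isolated)
Conditions: H2 (1 atm), 10% Pd/C, EtOAc, rt
Reagents that add atoms: none
Why: Hydrogenolysis of the benzyl ether frees the C8a phenol, which adds to the aldehyde of 15 to form the six-membered hemiacetal; the neutral conditions should leave C3 intact.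

**Step 11**
Reactants: 17 phloroglucinol
Product: 19 2,4,6-trihydroxybenzene-1,3-dicarbaldehyde (2,4-diformylphloroglucinol), via bis-iminium salt 18 (not isolated)
Conditions: POCl3 (2.1 equiv), DMF (2.1 equiv), 1,4-dioxane, rt; then H2O
Reagents that add atoms: N,N-dimethylformamide, CN(C)C=O; water, O
Why: Vilsmeier–Haack formylation, in which phloroglucinol takes up two chloroiminium ions, the third position being deactivated by the two iminium groups, and water hydrolyses 18 to the dialdehyde.

**Step 12**
Reactants: 16 1-[(3S)-2-hydroxy-5,7-dimethoxy-3-(propan-2-yl)-3,4-dihydro-2H-chromen-6-yl]-3-methylbutan-1-one (anomeric mixture); 19 2,4-diformylphloroglucinol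
Product: 22 5-[(2R,3S)-5,7-dimethoxy-6-(3-methylbutanoyl)-3-(propan-2-yl)-3,4-dihydro-2H-chromen-2-yl]-2,4,6-trihydroxybenzene-1,3-dicarbaldehyde, via benzylic carbinol 20 (not isolated), via ortho-quinone methide 21 (not isolated)
Conditions: NaOAc, AcOH, 80 °C
Reagents that add atoms: none
Why: In the acetate buffer lactol 16 reacts through its ring-opened hydroxy aldehyde tautomer (the open form already met as compound 15 in step 10, with which it stays in equilibrium), the single unsubstituted ring carbon of 19 adds to that formyl group to give carbinol 20, and loss of water leaves the ring-B ortho-quinone methide 21, whose methide carbon is C2. The closest known reaction type is the Knoevenagel-type generation of ortho-quinone methides from 2,4-diformylphloroglucinol and aliphatic aldehydes with capture in the same flask, joined to the oxa-Michael addition of a phenol to a quinone methide. The pyran ring closes by 6-exo-trig oxa-conjugate addition of the C8a hydroxyl to C2, which restores the aromaticity of ring B and forms O1–C2 after C2–C1′. C2 is set by the C3 centre: the addition is reversible and should settle in the half-chair that carries both the isopropyl group and the ring-B aryl group pseudo-equatorial, that is 2,3-trans and 2R,3S. Regioselectivity is built in, because 19 has one nucleophilic carbon, the C5 and C7 oxygens of ring A are methyl ethers so that only the oxygen para to the ketone can close, and C8 of ring A cannot reach C2. The step also needs C3 to keep its configuration, which rests on an amine-free, weakly acidic medium that enolises the α-branched aldehyde slowly and on a phenol placed to trap 21 before it can tautomerise to a styrene.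

**Step 13**
Reactants: 22 5-[(2R,3S)-5,7-dimethoxy-6-(3-methylbutanoyl)-3-(propan-2-yl)-3,4-dihydro-2H-chromen-2-yl]-2,4,6-trihydroxybenzene-1,3-dicarbaldehyde
Product: 23 5-[(2R,3S)-5,7-dihydroxy-6-(3-methylbutanoyl)-3-(propan-2-yl)-3,4-dihydro-2H-chromen-2-yl]-2,4,6-trihydroxybenzene-1,3-dicarbaldehyde (target)
Conditions: BCl3 (excess), n-Bu4NI, CH2Cl2, −78 °C → 0 °C; H2O
Reagents that add atoms: none
Why: Lewis-acid ether cleavage ortho to a carbonyl, in which BCl3 is held between the C6 ketone and each flanking methoxy oxygen and iodide removes the methyl groups by SN2; the low temperature and the boron-complexed, electron-poor ring B should keep the O1–C2 bond and both stereocentres in place.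

**Compound list**
1 | 4-hydroxy-2,6-dimethoxybenzaldehyde | O=Cc1c(OC)cc(O)cc1OC | starting material
2 | isobutylmagnesium bromide | CC(C)C[Mg]Br | starting material
3 | 4-(1-hydroxy-3-methylbutyl)-3,5-dimethoxyphenol (racemic) | CC(C)CC(O)c1c(OC)cc(O)cc1OC | intermediate
4 | 1-(4-hydroxy-2,6-dimethoxyphenyl)-3-methylbutan-1-one | CC(C)CC(=O)c1c(OC)cc(O)cc1OC | intermediate
5 | 1-[4-hydroxy-3-(hydroxymethyl)-2,6-dimethoxyphenyl]-3-methylbutan-1-one (salicyl alcohol, not isolated) | CC(C)CC(=O)c1c(OC)cc(O)c(CO)c1OC | intermediate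
6 | 6-hydroxy-2,4-dimethoxy-3-(3-methylbutanoyl)benzaldehyde | CC(C)CC(=O)c1c(OC)cc(O)c(C=O)c1OC | intermediate
7 | 6-(benzyloxy)-2,4-dimethoxy-3-(3-methylbutanoyl)benzaldehyde | CC(C)CC(=O)c1c(OC)cc(OCc2ccccc2)c(C=O)c1OC | intermediate
8 | 1-[4-(benzyloxy)-3-(hydroxymethyl)-2,6-dimethoxyphenyl]-3-methylbutan-1-one | CC(C)CC(=O)c1c(OC)cc(OCc2ccccc2)c(CO)c1OC | intermediate
9 | 1-[4-(benzyloxy)-3-(bromomethyl)-2,6-dimethoxyphenyl]-3-methylbutan-1-one | CC(C)CC(=O)c1c(OC)cc(OCc2ccccc2)c(CBr)c1OC | intermediate
10 | (4S)-4-benzyl-3-(3-methylbutanoyl)-1,3-oxazolidin-2-one | CC(C)CC(=O)N1C(=O)OC[C@@H]1Cc1ccccc1 | starting material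
11 | sodium (1Z)-1-[(4S)-4-benzyl-2-oxo-1,3-oxazolidin-3-yl]-3-methylbut-1-en-1-olate (not isolated) | CC(C)/C=C(\[O-])N1C(=O)OC[C@@H]1Cc1ccccc1.[Na+] | intermediate
12 | (4S)-4-benzyl-3-[(2S)-2-{[6-(benzyloxy)-2,4-dimethoxy-3-(3-methylbutanoyl)phenyl]methyl}-3-methylbutanoyl]-1,3-oxazolidin-2-one | CC(C)CC(=O)c1c(OC)cc(OCc2ccccc2)c(C[C@@H](C(C)C)C(=O)N2C(=O)OC[C@@H]2Cc2ccccc2)c1OC | intermediate
13 | S-ethyl (2S)-2-{[6-(benzyloxy)-2,4-dimethoxy-3-(3-methylbutanoyl)phenyl]methyl}-3-methylbutanethioate | CC(C)CC(=O)c1c(OC)cc(OCc2ccccc2)c(C[C@@H](C(C)C)C(=O)SCC)c1OC | intermediate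
14 | (2S)-2-{[6-(benzyloxy)-2,4-dimethoxy-3-(3-methylbutanoyl)phenyl]methyl}-3-methylbutanal | CC(C)CC(=O)c1c(OC)cc(OCc2ccccc2)c(C[C@@H](C(C)C)C=O)c1OC | intermediate
15 | (2S)-2-{[6-hydroxy-2,4-dimethoxy-3-(3-methylbutanoyl)phenyl]methyl}-3-methylbutanal (open form of 16, formed in step 10, not isolated) | CC(C)CC(=O)c1c(OC)cc(O)c(C[C@@H](C(C)C)C=O)c1OC | intermediate
16 | 1-[(3S)-2-hydroxy-5,7-dimethoxy-3-(propan-2-yl)-3,4-dihydro-2H-chromen-6-yl]-3-methylbutan-1-one (lactol, anomeric mixture) | CC(C)CC(=O)c1c(OC)cc2c(c1OC)C[C@@H](C(C)C)C(O)O2 | intermediate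
17 | phloroglucinol (benzene-1,3,5-triol) | Oc1cc(O)cc(O)c1 | starting material
18 | 2,4-bis[(dimethyliminio)methyl]benzene-1,3,5-triol dichloride (not isolated) | C[N+](C)=Cc1c(O)cc(O)c(C=[N+](C)C)c1O.[Cl-].[Cl-] | intermediate
19 | 2,4,6-trihydroxybenzene-1,3-dicarbaldehyde (2,4-diformylphloroglucinol) | O=Cc1c(O)cc(O)c(C=O)c1O | intermediate
20 | 5-{(2S)-1-hydroxy-2-{[6-hydroxy-2,4-dimethoxy-3-(3-methylbutanoyl)phenyl]methyl}-3-methylbutyl}-2,4,6-trihydroxybenzene-1,3-dicarbaldehyde (both carbinol epimers, not isolated) | CC(C)CC(=O)c1c(OC)cc(O)c(C[C@@H](C(C)C)C(O)c2c(O)c(C=O)c(O)c(C=O)c2O)c1OC | intermediate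
21 | 2,4-dihydroxy-5-{(2S)-2-{[6-hydroxy-2,4-dimethoxy-3-(3-methylbutanoyl)phenyl]methyl}-3-methylbutylidene}-6-oxocyclohexa-1,3-diene-1,3-dicarbaldehyde (ring-B ortho-quinone methide, not isolated) | CC(C)CC(=O)c1c(OC)cc(O)c(C[C@@H](C(C)C)C=C2C(=O)C(C=O)=C(O)C(C=O)=C2O)c1OC | intermediate
22 | 5-[(2R,3S)-5,7-dimethoxy-6-(3-methylbutanoyl)-3-(propan-2-yl)-3,4-dihydro-2H-chromen-2-yl]-2,4,6-trihydroxybenzene-1,3-dicarbaldehyde | CC(C)CC(=O)c1c(OC)cc2c(c1OC)C[C@@H](C(C)C)[C@H](c1c(O)c(C=O)c(O)c(C=O)c1O)O2 | intermediate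
23 | 5-[(2R,3S)-5,7-dihydroxy-6-(3-methylbutanoyl)-3-(propan-2-yl)-3,4-dihydro-2H-chromen-2-yl]-2,4,6-trihydroxybenzene-1,3-dicarbaldehyde | CC(C)CC(=O)c1c(O)cc2c(c1O)C[C@@H](C(C)C)[C@H](c1c(O)c(C=O)c(O)c(C=O)c1O)O2 | target

**Step count**
Total: 13 steps. Longest linear sequence: 12 steps (steps 1–10, 12 and 13); step 11 is a one-step branch.

**Steps most likely to fail**

Step 12. The C3 configuration may be lost by enolisation of the open aldehyde or by a 1,5-hydrogen shift in the quinone methide that gives a styrene, and the doubly formylated arene may add too slowly to the α-branched aldehyde. The fallback sets out from lactol 16 and phloroglucinol 17. With phloroglucinol in excess (TsOH cat., MeCN, rt), the same condensation, quinone methide formation and oxa-Michael closure should run at ambient temperature with a much more nucleophilic arene, giving 1-[(2R,3S)-5,7-dimethoxy-3-(propan-2-yl)-2-(2,4,6-trihydroxyphenyl)-3,4-dihydro-2H-chromen-6-yl]-3-methylbutan-1-one F1. Vilsmeier–Haack diformylation (POCl3, DMF, dioxane; then H2O) of the free phloroglucinol ring then passes through the bis-iminium salt of F1 F2 and returns to the route at 22. The price is a late formylation that must prefer ring B over C8 of the ketone-deactivated ring A.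

Step 13. The Lewis acid may open the O1–C2 bond by retro-oxa-Michael reaction through a ring-B quinone methide; reclosure through the freed C5 oxygen would transpose the acyl group and could epimerise C2. The second methyl ether may also be cleaved incompletely. The fallback sets out from 22. Ac2O, pyridine and DMAP give the ring-B tri-O-acetate of 22 F3, in which no free ortho or para hydroxyl can push the pyran open. BBr3 (CH2Cl2, −78 → 0 °C) can then be used at full strength on the two methyl ethers to give the ring-B tri-O-acetate of the target F4. Brief methanolysis (K2CO3, MeOH, 0 °C) removes the activated aryl acetates and arrives at target 23.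

Step 6. The trialkoxybenzyl bromide may ionise and condense with itself before it meets the enolate. The fallback sets out from aldehyde 7 and needs no benzylic halide. Perkin condensation with isovaleric anhydride (Et3N, 150 °C) gives (2E)-2-{[6-(benzyloxy)-2,4-dimethoxy-3-(3-methylbutanoyl)phenyl]methylidene}-3-methylbutanoic acid F5. Asymmetric hydrogenation (H2, MeOH, Ru(OAc)2(BINAP), the catalyst antipode being chosen by assay so that the 2S acid results) gives (2S)-2-{[6-(benzyloxy)-2,4-dimethoxy-3-(3-methylbutanoyl)phenyl]methyl}-3-methylbutanoic acid F6. Thioesterification (EtSH, DCC, DMAP, CH2Cl2, 0 °C) rejoins the route at thioester 13, bypassing steps 5–8.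

**Further compounds**
F1 | step 12 | 1-[(2R,3S)-5,7-dimethoxy-3-(propan-2-yl)-2-(2,4,6-trihydroxyphenyl)-3,4-dihydro-2H-chromen-6-yl]-3-methylbutan-1-one | CC(C)CC(=O)c1c(OC)cc2c(c1OC)C[C@@H](C(C)C)[C@H](c1c(O)cc(O)cc1O)O2
F2 | step 12 | bis-iminium salt of F1: 3,5-bis[(dimethyliminio)methyl] derivative of the trihydroxyphenyl ring, dichloride | CC(C)CC(=O)c1c(OC)cc2c(c1OC)C[C@@H](C(C)C)[C@H](c1c(O)c(C=[N+](C)C)c(O)c(C=[N+](C)C)c1O)O2.[Cl-].[Cl-]
F3 | step 13 | ring-B tri-O-acetate of 22 | CC(C)CC(=O)c1c(OC)cc2c(c1OC)C[C@@H](C(C)C)[C@H](c1c(OC(C)=O)c(C=O)c(OC(C)=O)c(C=O)c1OC(C)=O)O2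
F4 | step 13 | ring-B tri-O-acetate of target 23 | CC(C)CC(=O)c1c(O)cc2c(c1O)C[C@@H](C(C)C)[C@H](c1c(OC(C)=O)c(C=O)c(OC(C)=O)c(C=O)c1OC(C)=O)O2
F5 | step 6 | (2E)-2-{[6-(benzyloxy)-2,4-dimethoxy-3-(3-methylbutanoyl)phenyl]methylidene}-3-methylbutanoic acid | CC(C)CC(=O)c1c(OC)cc(OCc2ccccc2)c(/C=C(\C(C)C)C(O)=O)c1OC
F6 | step 6 | (2S)-2-{[6-(benzyloxy)-2,4-dimethoxy-3-(3-methylbutanoyl)phenyl]methyl}-3-methylbutanoic acid | CC(C)CC(=O)c1c(OC)cc(OCc2ccccc2)c(C[C@@H](C(C)C)C(O)=O)c1OC
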